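The plan disconnects both benzylic C–O bonds of the 12-membered dilactone back to C–H, so that the macrocycle is built in its robust bis-deoxy form. The key step exploits the two macrocyclic ArCH2 carbons, one on ring A (one aromatic H) and one on ring B (fully substituted). Each lies para to its ring's OMe-bearing carbon and holds the weakest, most electron-rich C–H bonds, whereas the adjacent OC(=O)-bearing methines are polarity-mismatched. One N-hydroxyphthalimide-mediated aerobic electrolysis converts both CH2 groups into ketones. Its precursor is the penta-O-TBS bis-deoxy dilactone. Both halves derive from one (S)-propylene oxide-based dihydroisocoumarin, joined once with inversion and once with retention.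

Key step: step 15

Remark on the chemistry: read from the SMILES, the OCH(CH3)–CH(OH) pair attached to ring B is (R,R) and the pair attached to ring A is (S,S), which is threo in both halves.

Design notes:
- The phenols travel as benzyl ethers through the KOH, fluoride and zerovalent palladium steps.
- They are exchanged for TBS ethers only on the closed bis-deoxy macrocycle. ArO–CH2Ph bonds would compete for the N-oxyl radical, and aryl silyl ethers would not survive the assembly.
- The doubly ortho-substituted acids are esterified once through the carboxylate (Mitsunobu, inversion) and once through a neutral thioester (retention). One epoxide enantiomer therefore serves both halves.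

Step 1
Reactants: 1 2-methoxyresorcinol
Product: 2 2,4-dihydroxy-3-methoxybenzoic acid
Conditions: KHCO3, CO2 (1 atm), H2O, reflux; then HCl
Reagents that add atoms: potassium hydrogen carbonate, [K+].OC([O-])=O (its CO2 unit; the CO2 atmosphere only holds the equilibrium)
Why: In this Kolbe–Schmitt carboxylation of a resorcinol, the phenoxide attacks CO2 at C4 (equal to C6 by symmetry), the only position ortho/para to both OH groups because C2 is blocked by OMe.

Step 2
Reactants: 2 2,4-dihydroxy-3-methoxybenzoic acid
Product: 4 2,4-bis(benzyloxy)-3-methoxybenzoic acid, via benzyl ester 3 (not isolated)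
Conditions: BnBr, K2CO3, DMF, 60 °C; then KOH, MeOH/H2O, 70 °C; then HCl
Reagents that add atoms: benzyl bromide, BrCc1ccccc1; potassium hydroxide, [K+].[OH-]
Why: Williamson O-alkylation of both phenols and the carboxylate is followed by saponification of the ester, which has only one ortho substituent and remains accessible, leaving the two aryl benzyl ethers in place.

Step 3
Reactants: 4 2,4-bis(benzyloxy)-3-methoxybenzoic acid; 5 (S)-propylene oxide
Product: 6 (S)-6,8-bis(benzyloxy)-7-methoxy-3-methylisochroman-1-one
Conditions: Pd(OAc)2 (5 mol%), N-acetyl-L-tert-leucine (10 mol%), KOAc, (CF3)2CHOH, 75 °C, sealed tube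
Reagents that add atoms: none
Why: In this known carboxylate-directed ortho C–H alkylation with a terminal epoxide (divalent palladium, mono-N-protected amino acid ligand), the only free ortho C–H is palladated, the aryl–Pd bond opens the epoxide at its CH2 terminus in SN2 fashion and the alkoxide lactonises, so the epoxide stereocentre is never touched and becomes (S)-C3.

Step 4
Reactants: 6 (S)-6,8-bis(benzyloxy)-7-methoxy-3-methylisochroman-1-one
Product: 9 2,4-bis(benzyloxy)-6-[(2S)-2-(tert-butyldimethylsilyloxy)propyl]-3-methoxybenzoic acid (ring A acid), via potassium hydroxy carboxylate 7 (not isolated), via bis-silyl derivative 8 (not isolated)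
Conditions: KOH, THF/MeOH/H2O, 50 °C, evaporate; TBSCl, imidazole, DMF, rt; then AcOH/THF/H2O, rt
Reagents that add atoms: potassium hydroxide, [K+].[OH-]; tert-butyldimethylsilyl chloride, CC(C)(C)[Si](C)(C)Cl
Why: Saponification, exhaustive silylation and selective hydrolysis of the labile silyl ester (the standard lactone-to-silyloxy-acid sequence) free the acid while the carbinol is masked against relactonisation, and since the C–O bond at the stereocentre is never broken, (S) is retained.

Step 5
Reactants: 6 (S)-6,8-bis(benzyloxy)-7-methoxy-3-methylisochroman-1-one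
Product: 10 (S)-6,8-bis(benzyloxy)-5-bromo-7-methoxy-3-methylisochroman-1-one
Conditions: NBS, MeCN, 0 °C to rt, dark
Reagents that add atoms: N-bromosuccinimide, O=C1CCC(=O)N1Br
Why: Electrophilic aromatic bromination should take C5, the only free position of the oxygenated ring (ortho and para to the two benzyloxy groups, meta to the carbonyl), while a polar solvent and darkness suppress radical attack on CH2 groups.

Step 6
Reactants: 10 (S)-6,8-bis(benzyloxy)-5-bromo-7-methoxy-3-methylisochroman-1-one
Product: 12 (S)-6,8-bis(benzyloxy)-5-hydroxy-7-methoxy-3-methylisochroman-1-one, via aryl boronate 11 (not isolated)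
Conditions: PdCl2(MeCN)2 (3 mol%), SPhos (12 mol%), HBpin, Et3N, 1,4-dioxane, 100 °C; then NaBO3·4H2O, THF/H2O, rt
Reagents that add atoms: pinacolborane, CC1(C)OBOC1(C)C (boryl group of 11 only); sodium perborate, [Na+].[O-]OB=O (phenol oxygen)
Why: Pd-catalysed borylation of a doubly ortho-substituted aryl bromide under a bulky biarylphosphine, followed by ipso oxidation of the C–B bond (1,2-aryl shift to peroxide oxygen), gives the phenol under conditions too weakly basic to open the lactone, so the side-chain oxygen cannot cyclise onto the aryl–Pd species.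

Step 7
Reactants: 12 (S)-6,8-bis(benzyloxy)-5-hydroxy-7-methoxy-3-methylisochroman-1-one
Product: 13 (S)-5,6,8-tris(benzyloxy)-7-methoxy-3-methylisochroman-1-one
Conditions: BnBr, K2CO3, DMF, 50 °C
Reagents that add atoms: benzyl bromide, BrCc1ccccc1
Why: Williamson ether synthesis on the phenoxide should proceed cleanly because anhydrous carbonate leaves the lactone and its stereocentre alone.

Step 8
Reactants: 13 (S)-5,6,8-tris(benzyloxy)-7-methoxy-3-methylisochroman-1-one
Product: 15 allyl 2,4,5-tris(benzyloxy)-6-[(2S)-2-hydroxypropyl]-3-methoxybenzoate (ring B alcohol), via potassium hydroxy carboxylate 14 (not isolated)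
Conditions: KOH, THF/MeOH/H2O, 50 °C, evaporate; allyl bromide, DMF, 0 °C to rt
Reagents that add atoms: potassium hydroxide, [K+].[OH-]; allyl bromide, C=CCBr
Why: Saponification followed by SN2 O-alkylation of the carboxylate builds the ester without any acyl activation, so the free (S)-carbinol is not drawn back into the lactone and the crowded ester is slow to relactonise.

Step 9
Reactants: 9 ring A acid; 15 ring B alcohol
Product: 16 allyl 2,4,5-tris(benzyloxy)-6-[(2R)-2-({2,4-bis(benzyloxy)-6-[(2S)-2-(tert-butyldimethylsilyloxy)propyl]-3-methoxybenzoyl}oxy)propyl]-3-methoxybenzoate (open diester)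
Conditions: PPh3, DIAD, toluene, 0 °C to rt
Reagents that add atoms: none
Why: In the Mitsunobu esterification the hindered acid reacts as a carboxylate nucleophile, so crowding at its carbonyl does not matter, the neutral medium keeps 15 from lactonising, and SN2 displacement of the oxyphosphonium group inverts the ring B side-chain carbon from (S) to the required (R).

Step 10
Reactants: 16 open diester
Product: 17 the corresponding ring B benzoic acid (allyl ester cleaved, OTBS kept)
Conditions: Pd(PPh3)4 (5 mol%), morpholine, THF, rt
Reagents that add atoms: none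
Why: Tsuji–Trost deallylation works here because zerovalent palladium ionises the allyl–oxygen bond far from the crowded carbonyl and morpholine traps the allyl unit, leaving the inner ester, the silyl ether and the benzyl ethers untouched.

Step 11
Reactants: 17 ring B benzoic acid
Product: 18 seco acid (free (2S)-2-hydroxypropyl group on ring A, free CO2H on ring B)
Conditions: HF·pyridine, pyridine, THF, 0 °C to rt
Reagents that add atoms: none
Why: Fluoride-driven cleavage of the secondary silyl ether in a pyridine-buffered, non-basic medium frees the carbinol without forming an alkoxide that could attack the neighbouring ring A ester.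

Step 12
Reactants: 18 seco acid
Product: 20 bis-deoxy dilactone pentabenzyl ether (12-membered; OCH(CH3) next to ring B (R), next to ring A (S)), via pyridyl thioester 19 (not isolated)
Conditions: (2-PyS)2, PPh3, toluene, rt; then syringe-pump addition into refluxing toluene (final ca. 1 mM)
Reagents that add atoms: 2,2'-dipyridyl disulfide, c1ccc(SSc2ccccn2)nc1 (its 2-pyridylthio group is held by 19 only)
Why: Corey–Nicolaou double-activation macrolactonisation, established for 2-alkoxy-6-alkylbenzoic acids, has no competing acyl centre and needs no external acid or base, the two ortho-phenylene units pre-fold the chain, and acyl–oxygen bond formation leaves the ring A side-chain carbon (S).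

Step 13
Reactants: 20 bis-deoxy dilactone pentabenzyl ether
Product: 21 bis-deoxy dilactone pentaphenol
Conditions: H2 (1 atm), Pd/C, EtOAc/THF, rt; filtration under Ar
Reagents that add atoms: none
Why: Hydrogenolysis removes the five aryl benzyl ethers, while the two ester C–O bonds are homobenzylic and no benzylic carbinol is present yet, so only the protecting groups are cleaved.

Step 14
Reactants: 21 bis-deoxy dilactone pentaphenol
Product: 22 bis-deoxy dilactone penta-TBS ether (key-step precursor)
Conditions: TBSOTf, 2,6-lutidine, CH2Cl2, 0 °C to rt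
Reagents that add atoms: tert-butyldimethylsilyl triflate, CC(C)(C)[Si](C)(C)OS(=O)(=O)C(F)(F)F
Why: Silylation with the triflate and a hindered base should also reach the hydrogen-bonded and flanked phenols, and it installs groups that have no weak C–H bond and that fluoride removes at the end.

Step 15
Reactants: 22 bis-deoxy dilactone penta-TBS ether
Product: 24 macrocyclic bis(alpha-acyloxy aryl ketone) penta-TBS ether, via ring A monoketone 23 (not isolated)
Conditions: N-hydroxyphthalimide (0.4 equiv), pyridine (2 equiv), LiClO4 (0.1 M), MeCN/CH2Cl2, O2 (1 atm), reticulated vitreous carbon anode, Pt cathode, divided cell, anode potential set just past the NHPI/pyridine wave located beforehand by cyclic voltammetry, rt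
Reagents that add atoms: dioxygen, O=O
Why: Pyridine-assisted one-electron oxidation of NHPI at the anode gives the phthalimide N-oxyl radical, which abstracts one hydrogen atom from each ArCH2 group; O2 traps the benzylic radicals, the peroxyl radicals take hydrogen from NHPI and so return the N-oxyl radical, and the secondary hydroperoxides lose water under pyridine to give the two ketones. The closest known reaction type is the NHPI-mediated electrochemical (or Co(OAc)2/NHPI aerobic) oxygenation of alkylarene methylene groups to aryl ketones. No ring is closed and no stereocentre is created; the two OCH(CH3) stereocentres are spectators, and only a weak base is present so that the new alpha-acyloxy ketones should not enolise. Site selectivity is needed for the two ArCH2 groups over the OCH(CH3) methines, the OCH3 groups and the silyl alkyl groups, and it rests on the lower strength of benzylic C–H bonds on donor-rich rings (para to the OMe-bearing carbon) and on the polarity mismatch between the electrophilic N-oxyl radical and C–H bonds next to an acyloxy oxygen, which is also why the phenols are silyl and not benzyl or acetal ethers here. Chemoselectivity is needed against electron transfer from the arenes, above all ring B, a masked hydroquinone, and it is secured by holding the anode at the mediator wave, by the ester group on each ring, by a divided cell that keeps cathodic superoxide away and by a fluoride-free electrolyte that spares the silyl ethers. Because each carbon passes through a radical and never a cation, the ortho ester and the vicinal acyloxy group have nothing to capture, so the macrocycle should not unravel to phthalides.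

Step 16
Reactants: 24 macrocyclic bis(alpha-acyloxy aryl ketone) penta-TBS ether
Product: 25 bis-threo diol penta-TBS ether ((R)-carbinol on ring B, (S)-carbinol on ring A)
Conditions: LiBH(s-Bu)3 (3 equiv), THF, −78 °C (to −40 °C if the ring B ketone lags); AcOH/THF added at −78 °C; pH 7 buffer
Reagents that add atoms: none
Why: In this Felkin–Anh-controlled hydride addition a bulky, non-chelating borohydride attacks each C=O anti to its own vicinal C–O(acyl) bond and past the small H, so the (R)-ester carbon induces the (R)-carbinol on ring B and the (S)-ester carbon the (S)-carbinol on ring A, while low temperature and acid quench before warming keep the alkoxides from attacking the ortho or vicinal ester.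

Step 17
Reactants: 25 bis-threo diol penta-TBS ether
Product: 26 CNP0086623.3 (target)
Conditions: HF·pyridine, pyridine, THF, 0 °C to rt, polypropylene vessel, Ar; pH 7 buffer
Reagents that add atoms: none
Why: Fluoride-driven Si–O cleavage in a pyridine-buffered, non-basic medium removes all five silyl groups, including any that may have moved to a benzylic oxygen in step 16, without touching a stereocentre or giving the carbinols the base they would need to translactonise.

Compound list
1 | 2-methoxyresorcinol | COc1c(O)cccc1O | starting material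
2 | 2,4-dihydroxy-3-methoxybenzoic acid | COc1c(O)ccc(C(=O)O)c1O | intermediate
3 | benzyl 2,4-bis(benzyloxy)-3-methoxybenzoate | COc1c(OCc2ccccc2)ccc(C(=O)OCc2ccccc2)c1OCc1ccccc1 | intermediate
4 | 2,4-bis(benzyloxy)-3-methoxybenzoic acid | COc1c(OCc2ccccc2)ccc(C(=O)O)c1OCc1ccccc1 | intermediate
5 | (S)-propylene oxide | C[C@H]1CO1 | starting material
6 | (S)-6,8-bis(benzyloxy)-7-methoxy-3-methylisochroman-1-one | C[C@H]1Cc2cc(OCc3ccccc3)c(OC)c(OCc3ccccc3)c2C(=O)O1 | intermediate
7 | potassium 2,4-bis(benzyloxy)-6-[(2S)-2-hydroxypropyl]-3-methoxybenzoate | [K+].COc1c(OCc2ccccc2)cc(C[C@H](C)O)c(C(=O)[O-])c1OCc1ccccc1 | intermediate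
8 | tert-butyldimethylsilyl 2,4-bis(benzyloxy)-6-[(2S)-2-(tert-butyldimethylsilyloxy)propyl]-3-methoxybenzoate | COc1c(OCc2ccccc2)cc(C[C@H](C)O[Si](C)(C)C(C)(C)C)c(C(=O)O[Si](C)(C)C(C)(C)C)c1OCc1ccccc1 | intermediate
9 | 2,4-bis(benzyloxy)-6-[(2S)-2-(tert-butyldimethylsilyloxy)propyl]-3-methoxybenzoic acid | COc1c(OCc2ccccc2)cc(C[C@H](C)O[Si](C)(C)C(C)(C)C)c(C(=O)O)c1OCc1ccccc1 | intermediate
10 | (S)-6,8-bis(benzyloxy)-5-bromo-7-methoxy-3-methylisochroman-1-one | C[C@H]1Cc2c(Br)c(OCc3ccccc3)c(OC)c(OCc3ccccc3)c2C(=O)O1 | intermediate
11 | (S)-6,8-bis(benzyloxy)-7-methoxy-3-methyl-5-(pinacolatoboryl)isochroman-1-one | C[C@H]1Cc2c(B3OC(C)(C)C(C)(C)O3)c(OCc3ccccc3)c(OC)c(OCc3ccccc3)c2C(=O)O1 | intermediate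
12 | (S)-6,8-bis(benzyloxy)-5-hydroxy-7-methoxy-3-methylisochroman-1-one | C[C@H]1Cc2c(O)c(OCc3ccccc3)c(OC)c(OCc3ccccc3)c2C(=O)O1 | intermediate
13 | (S)-5,6,8-tris(benzyloxy)-7-methoxy-3-methylisochroman-1-one | C[C@H]1Cc2c(OCc3ccccc3)c(OCc3ccccc3)c(OC)c(OCc3ccccc3)c2C(=O)O1 | intermediate
14 | potassium 2,4,5-tris(benzyloxy)-6-[(2S)-2-hydroxypropyl]-3-methoxybenzoate | [K+].COc1c(OCc2ccccc2)c(OCc2ccccc2)c(C[C@H](C)O)c(C(=O)[O-])c1OCc1ccccc1 | intermediate
15 | allyl 2,4,5-tris(benzyloxy)-6-[(2S)-2-hydroxypropyl]-3-methoxybenzoate | COc1c(OCc2ccccc2)c(OCc2ccccc2)c(C[C@H](C)O)c(C(=O)OCC=C)c1OCc1ccccc1 | intermediate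
16 | open diester (ring A acyl on the (R)-side-chain oxygen of ring B; (S)-OTBS on ring A; allyl ester on ring B) | COc1c(OCc2ccccc2)cc(C[C@H](C)O[Si](C)(C)C(C)(C)C)c(c1OCc1ccccc1)C(=O)O[C@H](C)Cc1c(OCc2ccccc2)c(OCc2ccccc2)c(OC)c(OCc2ccccc2)c1C(=O)OCC=C | intermediate
17 | ring B benzoic acid of 16 | COc1c(OCc2ccccc2)cc(C[C@H](C)O[Si](C)(C)C(C)(C)C)c(c1OCc1ccccc1)C(=O)O[C@H](C)Cc1c(OCc2ccccc2)c(OCc2ccccc2)c(OC)c(OCc2ccccc2)c1C(=O)O | intermediate
18 | seco acid | COc1c(OCc2ccccc2)cc(C[C@H](C)O)c(c1OCc1ccccc1)C(=O)O[C@H](C)Cc1c(OCc2ccccc2)c(OCc2ccccc2)c(OC)c(OCc2ccccc2)c1C(=O)O | intermediate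
19 | S-(2-pyridyl) thioester of 18 | COc1c(OCc2ccccc2)cc(C[C@H](C)O)c(c1OCc1ccccc1)C(=O)O[C@H](C)Cc1c(OCc2ccccc2)c(OCc2ccccc2)c(OC)c(OCc2ccccc2)c1C(=O)Sc1ccccn1 | intermediate
20 | bis-deoxy dilactone pentabenzyl ether | COc1c(OCc2ccccc2)cc2c(c1OCc1ccccc1)C(=O)O[C@H](C)Cc1c(OCc3ccccc3)c(OCc3ccccc3)c(OC)c(OCc3ccccc3)c1C(=O)O[C@@H](C)C2 | intermediate
21 | bis-deoxy dilactone pentaphenol | COc1c(O)cc2c(c1O)C(=O)O[C@H](C)Cc1c(O)c(O)c(OC)c(O)c1C(=O)O[C@@H](C)C2 | intermediate
22 | bis-deoxy dilactone penta-TBS ether | COc1c(O[Si](C)(C)C(C)(C)C)cc2c(c1O[Si](C)(C)C(C)(C)C)C(=O)O[C@H](C)Cc1c(O[Si](C)(C)C(C)(C)C)c(O[Si](C)(C)C(C)(C)C)c(OC)c(O[Si](C)(C)C(C)(C)C)c1C(=O)O[C@@H](C)C2 | intermediate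
23 | ring A monoketone penta-TBS ether | COc1c(O[Si](C)(C)C(C)(C)C)cc2c(c1O[Si](C)(C)C(C)(C)C)C(=O)O[C@H](C)Cc1c(O[Si](C)(C)C(C)(C)C)c(O[Si](C)(C)C(C)(C)C)c(OC)c(O[Si](C)(C)C(C)(C)C)c1C(=O)O[C@@H](C)C2=O | intermediate
24 | macrocyclic bis(alpha-acyloxy aryl ketone) penta-TBS ether | COc1c(O[Si](C)(C)C(C)(C)C)cc2c(c1O[Si](C)(C)C(C)(C)C)C(=O)O[C@H](C)C(=O)c1c(O[Si](C)(C)C(C)(C)C)c(O[Si](C)(C)C(C)(C)C)c(OC)c(O[Si](C)(C)C(C)(C)C)c1C(=O)O[C@@H](C)C2=O | intermediate
25 | bis-threo diol penta-TBS ether | COc1c(O[Si](C)(C)C(C)(C)C)cc2c(c1O[Si](C)(C)C(C)(C)C)C(=O)O[C@H](C)[C@H](O)c1c(O[Si](C)(C)C(C)(C)C)c(O[Si](C)(C)C(C)(C)C)c(OC)c(O[Si](C)(C)C(C)(C)C)c1C(=O)O[C@@H](C)[C@H]2O | intermediate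
26 | CNP0086623.3 | COc1c(O)cc2c(c1O)C(=O)O[C@H](C)[C@H](O)c1c(O)c(O)c(OC)c(O)c1C(=O)O[C@@H](C)[C@H]2O | target

Total step count: 17. Longest linear sequence: 16 (steps 1–3 and 5–17).

Steps most likely to fail

Step 15. Three processes may go wrong:
- Electron transfer from ring B to the anode or to the N-oxyl radical may outrun hydrogen abstraction, with loss of silyl groups and oxidation of the ring.
- Abstraction at the doubly flanked CH2 on ring B may stall at the stage of 23.
- Peroxidic intermediates may end as carbinols that translactonise.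

The fallback makes the C–O bonds by radical cross-coupling instead of O2 trapping. Setting out from 22, the mediated electrolysis is run under N2 with N-hydroxyphthalimide in stoichiometric excess. Each benzylic radical is then captured by a second N-oxyl radical (known benzylic C–H/N-oxyl coupling). This should give the bis(N-alkoxyphthalimide) F1 as a mixture of epimers at the two new centres, which are destroyed later. A known redox-neutral photoinduced N–O fragmentation ([Ru(bpy)3]Cl2, i-Pr2NEt, visible light, acetone) then expels phthalimide from each benzylic position and returns to the route at 24.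

Step 12. Acyl transfer from the doubly ortho-substituted thioester to the secondary OH may be so slow that oligomerisation takes over. Alternatively, the free side-chain OH may attack its own ring A ester, which would unzip the chain into six-membered lactones.

The fallback closes the ring through the carboxylate (Mitsunobu macrolactonisation), which needs the epimeric carbinol.
- Setting out from 4 and commercial (R)-propylene oxide (C[C@@H]1CO1), the conditions of step 3 should give the (R)-lactone F2.
- The conditions of step 4 lead through the potassium hydroxy carboxylate F3 and the bis-silyl derivative F4 to the (R)-silyloxy acid F5.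
- Mitsunobu coupling with 15 as in step 9 gives the (R,R)-diester F6.
- Deallylation as in step 10 gives the acid F7, and desilylation as in step 11 gives the (R,R)-seco acid F8.
- PPh3 and DIAD in toluene at high dilution then displace the activated ring A side-chain oxygen with the ring B carboxylate. This inverts that carbon from (R) to (S) and returns to the route at 20.

Step 16. Three processes may go wrong:
- The conformation of the macrocycle may override the Felkin–Anh preference and give poor facial selectivity.
- The bulky hydride may be sluggish at the doubly ortho-substituted ring B ketone.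
- A lithium alkoxide may attack the ortho ester or take over the vicinal acyl group.

The fallback replaces substrate control with stepwise reagent control through non-basic boron alkoxides (Corey–Bakshi–Shibata reduction). Setting out from 24, BH3·SMe2 (limiting) with (S)-2-methyl-CBS-oxazaborolidine in toluene at −20 °C should reduce the more accessible ring A ketone to the (S)-carbinol, the ring A hydroxy ketone F9. A second reduction with the oxazaborolidine of the required handedness should convert the ring B ketone into the (R)-carbinol. In both cases the reagent preference coincides with the Felkin–Anh sense, and the sequence returns to the route at 25.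

Further compounds
F1 | step 15 | bis(N-alkoxyphthalimide) of 22 (phthalimidooxy group on each benzylic carbon, epimer mixture there) | COc1c(O[Si](C)(C)C(C)(C)C)cc2c(c1O[Si](C)(C)C(C)(C)C)C(=O)O[C@H](C)C(ON3C(=O)c4ccccc4C3=O)c1c(O[Si](C)(C)C(C)(C)C)c(O[Si](C)(C)C(C)(C)C)c(OC)c(O[Si](C)(C)C(C)(C)C)c1C(=O)O[C@@H](C)C2ON1C(=O)c3ccccc3C1=O
F2 | step 12 | (R)-6,8-bis(benzyloxy)-7-methoxy-3-methylisochroman-1-one | C[C@@H]1Cc2cc(OCc3ccccc3)c(OC)c(OCc3ccccc3)c2C(=O)O1
F3 | step 12 | potassium 2,4-bis(benzyloxy)-6-[(2R)-2-hydroxypropyl]-3-methoxybenzoate | [K+].COc1c(OCc2ccccc2)cc(C[C@@H](C)O)c(C(=O)[O-])c1OCc1ccccc1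
F4 | step 12 | tert-butyldimethylsilyl 2,4-bis(benzyloxy)-6-[(2R)-2-(tert-butyldimethylsilyloxy)propyl]-3-methoxybenzoate | COc1c(OCc2ccccc2)cc(C[C@@H](C)O[Si](C)(C)C(C)(C)C)c(C(=O)O[Si](C)(C)C(C)(C)C)c1OCc1ccccc1
F5 | step 12 | 2,4-bis(benzyloxy)-6-[(2R)-2-(tert-butyldimethylsilyloxy)propyl]-3-methoxybenzoic acid | COc1c(OCc2ccccc2)cc(C[C@@H](C)O[Si](C)(C)C(C)(C)C)c(C(=O)O)c1OCc1ccccc1
F6 | step 12 | (R,R)-open diester (epimer of 16 at the silyloxy carbon) | COc1c(OCc2ccccc2)cc(C[C@@H](C)O[Si](C)(C)C(C)(C)C)c(c1OCc1ccccc1)C(=O)O[C@H](C)Cc1c(OCc2ccccc2)c(OCc2ccccc2)c(OC)c(OCc2ccccc2)c1C(=O)OCC=C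
F7 | step 12 | ring B benzoic acid of F6 | COc1c(OCc2ccccc2)cc(C[C@@H](C)O[Si](C)(C)C(C)(C)C)c(c1OCc1ccccc1)C(=O)O[C@H](C)Cc1c(OCc2ccccc2)c(OCc2ccccc2)c(OC)c(OCc2ccccc2)c1C(=O)O
F8 | step 12 | (R,R)-seco acid (epimer of 18 at the carbinol carbon) | COc1c(OCc2ccccc2)cc(C[C@@H](C)O)c(c1OCc1ccccc1)C(=O)O[C@H](C)Cc1c(OCc2ccccc2)c(OCc2ccccc2)c(OC)c(OCc2ccccc2)c1C(=O)O
F9 | step 16 | ring A hydroxy ketone penta-TBS ether ((S)-carbinol on ring A, ring B ketone intact) | COc1c(O[Si](C)(C)C(C)(C)C)cc2c(c1O[Si](C)(C)C(C)(C)C)C(=O)O[C@H](C)C(=O)c1c(O[Si](C)(C)C(C)(C)C)c(O[Si](C)(C)C(C)(C)C)c(OC)c(O[Si](C)(C)C(C)(C)C)c1C(=O)O[C@@H](C)[C@H]2O
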